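All runs were computed from invented constants, and the scatter is random.

Target is what you want from this substrate, and you are asked when it stands highest in the flask and how long it stays near that height.

| flask | substrate | remark | time |
|---|---|---|---|
| noon | 0.59 M | run made earlier |  |
| dawn | 1.3 M | run made earlier |  |
| flask | 0.88 M |  | 15 d |

- noon (time / d: target / %): 1.25: 31.2; 2.08: 35.3; 3.00: 35.8; 5.00: 32.8; 8.00: 25.5; 12.0: 15.7; 20.0: 6.6
- dawn (time / d: target / %): 1.25: 33.7; 2.08: 41.4; 3.00: 44.7; 5.00: 50.1; 8.00: 53.5; 12.0: 50.1; 20.0: 34.6

(each reading ± 0.5 percentage points)

* the moment within 15 d at which there is most target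
* the amount of target, in percent of the substrate charged, at that time
* earliest time at which at least nineteen twentieths of that best amount are there, in d
* latest time at which they still are, in d

- a reading or a percentage of target counts all its forms, free or not

Climb the time scales from the fastest. At the first reading, 1.25 d, the noon run shows 31.2% and the dawn run 33.7%, a gap of 2.5 percentage points although dawn holds twice the charge. So the early rise says little about charge. The next rung does: the highest noon reading is 35.8% at 3.00 d, the highest dawn reading 53.5% at 8.00 d. On the slowest rung, the last two noon readings give a halving time of 6.40 d, longer than the time of the first reading.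

Take the rise of the highest reading per molar of starting [substrate], 0.249 L mol⁻¹ as a fraction of the charge, and call it the height gain. The new flask's charge lies 0.408 of the way from the noon charge to the dawn charge, so interpolate the time of the highest reading by that share, which puts the top of this flask at 5.04 d, and let the height gain put its height at 43.0%.

Now go round once more with that time. At 5.00 d noon reads 32.8%, past its top, and dawn reads 50.1%, short of its top, so mixing them by charge gives 39.9%, lower than the height gain gave. That mix joins two shoulders, not two tops, so keep 43.0% at 5.04 d.

The forecast, earlier and lower than this reckoning, says 40.5% at 4.1 d, within 2.2 d to 6.3 d: “Formation matches loss near 4 d”.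

The flask gives 43.3% at 5.14 d, and holds the share of that asked for from 2.88 d to 7.95 d. Counted in that target, crystals stand at 24.5% of the substrate charged at 5.14 d.

    substrate ⇌ target (K = 9.35, k = 4.08 × 10⁻⁴ min⁻¹)
    substrate ⇌ isomer of the product (K = 1.87, k = 4.77 × 10⁻⁴ min⁻¹)
    crystals ⇌ target, rate k3*(cs3 - [target]) while solid is left; crystals form when [target] > cs3 (solubility = 0.160 M, k = 0.0824 min⁻¹)
    substrate + target ⇌ idle adduct, settled at all times (K = 0.396 L mol⁻¹)
    target → over-reaction product (k = 1.64 × 10⁻⁴ min⁻¹)

From noon to this flask the height gain comes out at 0.259 L mol⁻¹. Carried down from noon to the same flask with 0.22 M of substrate, the height gain gives 26.6%, and that flask reaches 33.8%.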